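**Retrosynthetic overview** (ring numbering of the target: O1, O2, C3 bearing CH2CO2H, C4 bearing CH3, C5 = CH2, C6 quaternary)
- The C3–CH2CO2H bond is made last on the ring: an acetate enol silane adds axially to the cyclic peroxycarbenium ion (O2=C3+) of a 3-methoxy-1,2-dioxane, with C4 and C6 locking the half-chair.
- The 1,2-dioxane, the only ring, is formed once by a formal [3+3] annulation that makes C5–C6 and O2–C3: a ketone-derived silylperoxycarbenium ion (C6–O1–O2) plus an enantiopure 2-methylcyclopropyl silyl ether (C5–C4–C3).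
- Enabling feature: the O1–O2 unit sits between C6, a ketone-level carbon (peroxycarbenium carbon), and C3, which can be carried at acetal level; the unsubstituted C5 methylene next to the methyl-bearing C4 makes C5–C4–C3 an aldehyde homoenolate, i.e. a cyclopropanol ether.
- The side-chain stereocentre is set by Cu-catalysed asymmetric conjugate addition; C4 is bought with (R)-propylene oxide; C3 is relayed from C4 and C6.
- C6 is not reliably controlled in this plan; its epimer is expected and is separated after the C3 substitution.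

Key step: step 12

Assumptions: 9-phenylnonan-1-ol is taken as commercially available. Centres that are ionised later (the ketal carbon of the peroxyketal, the anomeric C3 of the peroxyacetals) are written without a descriptor.

Step 1
Reactants: 1 9-phenylnonan-1-ol
Product: 2 9-phenylnonanal
Conditions: TEMPO (10 mol%), PhI(OAc)2 (1.1 equiv), CH2Cl2, rt
Reagents that add atoms: none
Why: The TEMPO/PhI(OAc)2 oxidation of a primary alkanol should stop cleanly at the aldehyde.

Step 2
Reactants: 2 9-phenylnonanal; 3 1-(triphenyl-λ5-phosphanylidene)propan-2-one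
Product: 4 (3E)-12-phenyldodec-3-en-2-one
Conditions: CH2Cl2, 40 °C
Reagents that add atoms: none
Why: Wittig olefination with a stabilised acyl ylide should give the (E)-enone selectively.

Step 3
Reactants: 4 (3E)-12-phenyldodec-3-en-2-one
Product: 5 (4R)-4-methyl-12-phenyldodecan-2-one
Conditions: MeMgBr (1.2 equiv), CuBr·SMe2 (5 mol%), Josiphos-type ligand (6 mol%, antipode selected for the R product), t-BuOMe, −75 °C; aq NH4Cl
Reagents that add atoms: methylmagnesium bromide, C[Mg]Br
Why: Cu/Josiphos-catalysed asymmetric conjugate addition of MeMgBr to linear acyclic (E)-enones is a close precedent, and the ligand antipode sets the 4R centre (the side-chain stereocentre of the target) by catalyst control.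

Step 4
Reactants: 5 (4R)-4-methyl-12-phenyldodecan-2-one
Product: 6 triethyl{[(4R)-4-methyl-12-phenyldodec-1-en-2-yl]oxy}silane
Conditions: LDA (1.1 equiv), THF, −78 °C; Et3SiCl, −78 → 0 °C
Reagents that add atoms: chlorotriethylsilane, CC[Si](Cl)(CC)CC
Why: Kinetic enolisation of a methyl ketone with LDA removes a methyl proton, and O-silylation should give the terminal enol silane without touching the β-stereocentre.

Step 5
Reactants: 6 triethyl{[(4R)-4-methyl-12-phenyldodec-1-en-2-yl]oxy}silane
Product: 7 triethyl{[(4R)-4-methyl-12-phenyl-2-(triethylsilylperoxy)dodecan-2-yl]oxy}silane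
Conditions: Co(thd)2 (5 mol%), Et3SiH (2 equiv), O2 (1 atm), ClCH2CH2Cl, rt
Reagents that add atoms: dioxygen, O=O; triethylsilane, CC[SiH](CC)CC
Why: Cobalt-catalysed Isayama–Mukaiyama silylperoxidation of silyl enol ethers puts H on the terminal carbon and the silylperoxy group on the oxygenated carbon, giving the silyl monoperoxyketal (its ketal centre is uncontrolled and irrelevant, since it is ionised in step 12).

Step 6
Reactants: 8 (2R)-2-methyloxirane; 9 triethyl phosphonoacetate
Product: 10 ethyl (1S,2S)-2-methylcyclopropane-1-carboxylate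
Conditions: NaOt-Bu, DME, 130 °C, sealed vessel
Reagents that add atoms: none
Why: In the Wadsworth–Emmons cyclopropanation the phosphonoacetate anion opens the epoxide at CH2 and the phosphate is then displaced 3-exo-tet with inversion at the methyl-bearing carbon, which should give the trans ester with 2S from the purchased R epoxide.

Step 7
Reactants: 10 ethyl (1S,2S)-2-methylcyclopropane-1-carboxylate
Product: 11 (1S,2S)-N-methoxy-N,2-dimethylcyclopropane-1-carboxamide
Conditions: MeNH(OMe)·HCl (1.5 equiv), i-PrMgCl (3 equiv), THF, −20 → 0 °C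
Reagents that add atoms: N,O-dimethylhydroxylamine hydrochloride, CNOC.Cl
Why: Direct aminolysis of the ester by the magnesium amide of N,O-dimethylhydroxylamine is a standard Weinreb amide synthesis that leaves the ring stereocentres untouched.

Step 8
Reactants: 11 (1S,2S)-N-methoxy-N,2-dimethylcyclopropane-1-carboxamide
Product: 12 1-[(1S,2S)-2-methylcyclopropyl]ethan-1-one
Conditions: MeMgBr (1.2 equiv), Et2O, 0 °C; aq NH4Cl (volatile product kept as Et2O solution)
Reagents that add atoms: methylmagnesium bromide, C[Mg]Br
Why: In the Weinreb ketone synthesis the chelated tetrahedral intermediate prevents over-addition.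

Step 9
Reactants: 12 1-[(1S,2S)-2-methylcyclopropyl]ethan-1-one
Product: 13 (1S,2S)-2-methylcyclopropyl acetate
Conditions: CF3CO3H (from (CF3CO)2O and urea·H2O2), Na2HPO4, CH2Cl2, 0 °C → rt
Reagents that add atoms: trifluoroperacetic acid, OOC(=O)C(F)(F)F
Why: In the Baeyer–Villiger oxidation of methyl cyclopropyl ketones the cyclopropyl group migrates in preference to methyl and with retention of configuration, the classical entry to cyclopropyl acetates.

Step 10
Reactants: 13 (1S,2S)-2-methylcyclopropyl acetate
Product: 14 (1S,2S)-2-methylcyclopropan-1-ol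
Conditions: LiAlH4 (0.6 equiv), Et2O, 0 °C; Fieser work-up (used as dried Et2O solution)
Reagents that add atoms: none
Why: Hydride cleavage of the acetate avoids the aqueous base that isomerises cyclopropanols to aldehydes, and no bond to a stereocentre is touched.

Step 11
Reactants: 14 (1S,2S)-2-methylcyclopropan-1-ol
Product: 15 triethyl{[(1S,2S)-2-methylcyclopropyl]oxy}silane
Conditions: Et3SiCl, imidazole, Et2O/CH2Cl2, 0 °C → rt
Reagents that add atoms: chlorotriethylsilane, CC[Si](Cl)(CC)CC
Why: Imidazole-mediated O-silylation of the secondary cyclopropanol is a standard protection that keeps the medium non-basic enough to avoid ring opening.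

Step 12
Reactants: 7 triethyl{[(4R)-4-methyl-12-phenyl-2-(triethylsilylperoxy)dodecan-2-yl]oxy}silane; 15 triethyl{[(1S,2S)-2-methylcyclopropyl]oxy}silane
Product: 17 (4S,6R)-3-methoxy-4,6-dimethyl-6-[(2R)-2-methyl-10-phenyldecyl]-1,2-dioxane, via silyl peroxyacetal 16 (not isolated)
Conditions: 15 (2 equiv), TMSOTf (20 mol%), CH2Cl2, −78 °C; then MeOH, −78 → 0 °C
Reagents that add atoms: methanol, CO
Why: Proposed new method: TMSOTf ionises 7 (loss of Et3SiO–) to the silylperoxycarbenium ion R(Me)C6=O1+–O2SiEt3; the oxygen-activated ring bond of the siloxycyclopropane 15 (a homo-enol ether) attacks it through its unsubstituted CH2 (target C5), forming C5–C6 and opening the ring to an O-silyl oxocarbenium ion at C3, which the silylperoxy oxygen O2 captures with loss of Et3Si+ (the chain carrier) to form O2–C3 and give 16, converted in the same flask by MeOH and the acid present into the stable methyl peroxyacetal 17. The closest known reaction types are the Lewis-acid annulation of silylperoxycarbenium ions with alkenes to 1,2-dioxolanes (the same C–C then O–C sequence as a [3+2]), the electrophilic ring opening of siloxycyclopropanes as homoenolate equivalents, and the formal [3+3] annulations of cyclopropanes with nitrones; what is new is a cyclopropane σ-bond as partner of a peroxycarbenium ion. The 1,2-dioxane closes by 6-exo-trig attack of O2 on the C3=O+ carbon after the intermolecular C–C bond formation. C4 comes with 15 and is untouched, since no bond to it is made or broken; C3 forms as an anomeric mixture, which is irrelevant because it is re-ionised in step 13; C6 is created in an open transition state in which CH3 and the CH2R chain differ little, so no reliable control is claimed and the 6S epimer is expected alongside, to be removed after step 13. The step needs regioselective attack at the unsubstituted ring CH2 with cleavage of the bond to the oxygen-bearing carbon, which the siloxy donor and sterics should secure, and it needs C–C bond formation to outrun Criegee rearrangement and enolisation of the cation, for which low temperature and excess 15 are used.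

Step 13
Reactants: 17 (4S,6R)-3-methoxy-4,6-dimethyl-6-[(2R)-2-methyl-10-phenyldecyl]-1,2-dioxane; 18 tert-butyl[(1-methoxyethenyl)oxy]dimethylsilane
Product: 19 methyl 2-[(3S,4S,6R)-4,6-dimethyl-6-[(2R)-2-methyl-10-phenyldecyl]-1,2-dioxan-3-yl]acetate
Conditions: 18 (2 equiv), TMSOTf (30 mol%), CH2Cl2, −78 °C; chromatographic removal of the 6S series
Reagents that add atoms: none
Why: Lewis-acid substitution of cyclic peroxyacetals by silyl ketene acetals (Mukaiyama-type addition to a cyclic peroxycarbenium ion) is known, and here the half-chair with C4–CH3 and the C6 chain pseudo-equatorial is locked because its alternative has them syn-diaxial, so axial attack at C3 on the face away from the pseudo-axial C6–CH3 should give the 3,4-cis (3S) ester.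

Step 14
Reactants: 19 methyl 2-[(3S,4S,6R)-4,6-dimethyl-6-[(2R)-2-methyl-10-phenyldecyl]-1,2-dioxan-3-yl]acetate
Product: 20 2-[(3S,4S,6R)-4,6-dimethyl-6-[(2R)-2-methyl-10-phenyldecyl]-1,2-dioxan-3-yl]acetic acid
Conditions: LiOH·H2O (2 equiv), THF/H2O 3:1, 0 °C; then 1 M HCl to pH 3
Reagents that add atoms: lithium hydroxide, [Li+].[OH-]
Why: Cold LiOH saponification of methyl esters next to dialkyl peroxides is precedented for 1,2-dioxolane- and 1,2-dioxane-3-acetates and should be faster than α-deprotonation, so C3 should be kept.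

**Compound list**
1 | 9-phenylnonan-1-ol | OCCCCCCCCCc1ccccc1 | starting material
2 | 9-phenylnonanal | O=CCCCCCCCCc1ccccc1 | intermediate
3 | 1-(triphenyl-λ5-phosphanylidene)propan-2-one | CC(=O)C=P(c1ccccc1)(c1ccccc1)c1ccccc1 | starting material
4 | (3E)-12-phenyldodec-3-en-2-one | CC(=O)/C=C/CCCCCCCCc1ccccc1 | intermediate
5 | (4R)-4-methyl-12-phenyldodecan-2-one | C[C@H](CCCCCCCCc1ccccc1)CC(C)=O | intermediate
6 | triethyl{[(4R)-4-methyl-12-phenyldodec-1-en-2-yl]oxy}silane | C[C@H](CCCCCCCCc1ccccc1)CC(=C)O[Si](CC)(CC)CC | intermediate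
7 | triethyl{[(4R)-4-methyl-12-phenyl-2-(triethylsilylperoxy)dodecan-2-yl]oxy}silane (both C2 epimers) | C[C@H](CCCCCCCCc1ccccc1)CC(C)(O[Si](CC)(CC)CC)OO[Si](CC)(CC)CC | intermediate
8 | (2R)-2-methyloxirane | C[C@@H]1CO1 | starting material
9 | triethyl phosphonoacetate | CCOC(=O)CP(=O)(OCC)OCC | starting material
10 | ethyl (1S,2S)-2-methylcyclopropane-1-carboxylate | C[C@H]1C[C@@H]1C(=O)OCC | intermediate
11 | (1S,2S)-N-methoxy-N,2-dimethylcyclopropane-1-carboxamide | C[C@H]1C[C@@H]1C(=O)N(C)OC | intermediate
12 | 1-[(1S,2S)-2-methylcyclopropyl]ethan-1-one | C[C@H]1C[C@@H]1C(C)=O | intermediate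
13 | (1S,2S)-2-methylcyclopropyl acetate | C[C@H]1C[C@@H]1OC(C)=O | intermediate
14 | (1S,2S)-2-methylcyclopropan-1-ol | C[C@H]1C[C@@H]1O | intermediate
15 | triethyl{[(1S,2S)-2-methylcyclopropyl]oxy}silane | C[C@H]1C[C@@H]1O[Si](CC)(CC)CC | intermediate
16 | triethyl{[(4S,6R)-4,6-dimethyl-6-[(2R)-2-methyl-10-phenyldecyl]-1,2-dioxan-3-yl]oxy}silane (C3 anomers) | C[C@H](CCCCCCCCc1ccccc1)C[C@]1(C)C[C@H](C)C(O[Si](CC)(CC)CC)OO1 | intermediate
17 | (4S,6R)-3-methoxy-4,6-dimethyl-6-[(2R)-2-methyl-10-phenyldecyl]-1,2-dioxane (C3 anomers) | C[C@H](CCCCCCCCc1ccccc1)C[C@]1(C)C[C@H](C)C(OC)OO1 | intermediate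
18 | tert-butyl[(1-methoxyethenyl)oxy]dimethylsilane | C=C(OC)O[Si](C)(C)C(C)(C)C | starting material
19 | methyl 2-[(3S,4S,6R)-4,6-dimethyl-6-[(2R)-2-methyl-10-phenyldecyl]-1,2-dioxan-3-yl]acetate | C[C@H](CCCCCCCCc1ccccc1)C[C@]1(C)C[C@H](C)[C@H](CC(=O)OC)OO1 | intermediate
20 | 2-[(3S,4S,6R)-4,6-dimethyl-6-[(2R)-2-methyl-10-phenyldecyl]-1,2-dioxan-3-yl]acetic acid | C[C@H](CCCCCCCCc1ccccc1)C[C@]1(C)C[C@H](C)[C@H](CC(=O)O)OO1 | target

Total step count: 14. Longest linear sequence: 9 steps (steps 6–14, from (2R)-2-methyloxirane).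

**Steps most likely to fail**

Step 12 (the proposed new method). The cyclopropane σ-bond may be too weak a nucleophile, so that Criegee-type rearrangement or α-deprotonation of the peroxycarbenium ion and acid-induced opening of the cyclopropane outrun C–C bond formation; in addition the bond is expected to form without facial bias at C6. The fallback uses known chemistry, sets out from 5 and comes back at 17. Kinetic enolisation of 5 (LDA, THF, −78 °C) and trapping with PhNTf2 should give (4R)-4-methyl-12-phenyldodec-1-en-2-yl trifluoromethanesulfonate F1. Negishi coupling (Pd(dppf)Cl2, THF, 50 °C) with [(2R)-3-methoxy-2-methyl-3-oxopropyl]zinc bromide F2, made from commercial methyl (R)-3-bromo-2-methylpropanoate with Zn/LiCl, should give methyl (2S,6R)-2,6-dimethyl-4-methylidene-14-phenyltetradecanoate F3. DIBAL-H (CH2Cl2, −78 °C) would give (2S,6R)-2,6-dimethyl-4-methylidene-14-phenyltetradecanal F4, and HC(OMe)3/PPTS/MeOH its acetal (2S,6R)-1,1-dimethoxy-2,6-dimethyl-4-methylidene-14-phenyltetradecane F5. Isayama–Mukaiyama silylperoxidation of the 1,1-disubstituted alkene (Co(thd)2, O2, Et3SiH) would give triethyl{[(2S,4R,6R)-1,1-dimethoxy-2,4,6-trimethyl-14-phenyltetradecan-4-yl]peroxy}silane F6 together with its 4-epimer. p-TsOH in MeOH should then remove the silyl group and close the hydroperoxide 6-exo onto the acetal to give 17. This route is also unselective at C6, and the epimers are separated at the same place as in the main route.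

Step 13. The very reactive ketene acetal may react close to diffusion control and erode the axial preference at C3, and proton loss from C4 of the cyclic cation may compete. The fallback sets out from 17 and comes back at 20. The weaker and more selective π-nucleophile allyltrimethylsilane (SnCl4, CH2Cl2, −78 °C, a known substitution of cyclic peroxyacetals) should give (3S,4S,6R)-4,6-dimethyl-6-[(2R)-2-methyl-10-phenyldecyl]-3-(prop-2-en-1-yl)-1,2-dioxane F7. Lemieux–Johnson cleavage (OsO4 cat., NaIO4, 2,6-lutidine, dioxane/H2O) would give 2-[(3S,4S,6R)-4,6-dimethyl-6-[(2R)-2-methyl-10-phenyldecyl]-1,2-dioxan-3-yl]acetaldehyde F8, and Pinnick oxidation (NaClO2, NaH2PO4, 2-methylbut-2-ene) then gives 20.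

Step 14. Hydroxide may deprotonate α to the ester and open the ring by retro-oxa-Michael elimination, and re-closure would epimerise C3 towards the more stable trans isomer; base-induced Kornblum–DeLaMare cleavage at C3–H is a second possibility. The fallback sets out from 17 and comes back at 20 without any basic step. The silyl ketene thioacetal [1-(ethylsulfanyl)ethenyl]oxy(trimethyl)silane F9 (from commercial S-ethyl thioacetate, LDA, Me3SiCl) is used in the step 13 protocol to give S-ethyl 2-[(3S,4S,6R)-4,6-dimethyl-6-[(2R)-2-methyl-10-phenyldecyl]-1,2-dioxan-3-yl]ethanethioate F10. Silver-assisted hydrolysis (AgNO3, 2,6-lutidine, THF/H2O, rt) then gives 20.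

Further compounds
F1 | step 12 | (4R)-4-methyl-12-phenyldodec-1-en-2-yl trifluoromethanesulfonate | C[C@H](CCCCCCCCc1ccccc1)CC(=C)OS(=O)(=O)C(F)(F)F
F2 | step 12 | [(2R)-3-methoxy-2-methyl-3-oxopropyl]zinc bromide | COC(=O)[C@@H](C)C[Zn]Br
F3 | step 12 | methyl (2S,6R)-2,6-dimethyl-4-methylidene-14-phenyltetradecanoate | C[C@H](CCCCCCCCc1ccccc1)CC(=C)C[C@H](C)C(=O)OC
F4 | step 12 | (2S,6R)-2,6-dimethyl-4-methylidene-14-phenyltetradecanal | C[C@H](CCCCCCCCc1ccccc1)CC(=C)C[C@H](C)C=O
F5 | step 12 | (2S,6R)-1,1-dimethoxy-2,6-dimethyl-4-methylidene-14-phenyltetradecane | C[C@H](CCCCCCCCc1ccccc1)CC(=C)C[C@H](C)C(OC)OC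
F6 | step 12 | triethyl{[(2S,4R,6R)-1,1-dimethoxy-2,4,6-trimethyl-14-phenyltetradecan-4-yl]peroxy}silane | C[C@H](CCCCCCCCc1ccccc1)C[C@@](C)(OO[Si](CC)(CC)CC)C[C@H](C)C(OC)OC
F7 | step 13 | (3S,4S,6R)-4,6-dimethyl-6-[(2R)-2-methyl-10-phenyldecyl]-3-(prop-2-en-1-yl)-1,2-dioxane | C[C@H](CCCCCCCCc1ccccc1)C[C@]1(C)C[C@H](C)[C@H](CC=C)OO1
F8 | step 13 | 2-[(3S,4S,6R)-4,6-dimethyl-6-[(2R)-2-methyl-10-phenyldecyl]-1,2-dioxan-3-yl]acetaldehyde | C[C@H](CCCCCCCCc1ccccc1)C[C@]1(C)C[C@H](C)[C@H](CC=O)OO1
F9 | step 14 | [1-(ethylsulfanyl)ethenyl]oxy(trimethyl)silane | C=C(SCC)O[Si](C)(C)C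
F10 | step 14 | S-ethyl 2-[(3S,4S,6R)-4,6-dimethyl-6-[(2R)-2-methyl-10-phenyldecyl]-1,2-dioxan-3-yl]ethanethioate | C[C@H](CCCCCCCCc1ccccc1)C[C@]1(C)C[C@H](C)[C@H](CC(=O)SCC)OO1
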